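**Plan**
1. Numbering: chain C1 (CH2OH), C2, C3, C4 (methyl C15). Ring A (cyclohexene) is C5–C10, with the chain on C5, ester oxygen O6 on C6 and methyl C14 on C10. Ring B (lactone) is C7, C11 (=C13H2), C12 (=O), O8, C8.
2. Enabling feature: C4 bears a methyl group and is bonded to the ring A alkene C5=C10. With C4–C15 drawn as a double bond, C10=C5–C4=C15 is the 1,3-diene that an enyne metathesis leaves behind.
3. Cuts in retrosynthetic order: O6–acyl and C11=C13; H2 off C4–C15; C5=C10 and C4=C15 (back to a methallyl group on C9 and the alkyne C5≡C4); C5–C6 (acetylide plus aldehyde); C10=CH2 (ketone methylenation). C6 and C10 are then rejoined as the alkene of a methylcyclopentene, whose C7–C11 bond comes from a Claisen rearrangement and whose C10–C14 bond comes from MeLi.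
4. Forward order: ring B is made first, cis-fused to a sacrificial cyclopentene. Ozonolysis opens that carbocycle into two different carbonyl arms, the C1–C5 chain is joined at C6, and ring A closes last by metathesis.
5. Stereochemistry: C8 is bought with (R)-4-silyloxycyclopentenone. C7 follows by suprafacial [3,3] transfer, C6 by catalyst-controlled transfer hydrogenation of an ynone, and C4 by O6-directed hydrogenation. The ester centre comes with (R)-2-methylbutanoic acid.

Key step: step 10

Assumption: (R)-4-[(tert-butyldimethylsilyl)oxy]cyclopent-2-enone and (R)-2-methylbutanoic acid are purchased as single enantiomers, and the two C6 epimers formed in step 6 are carried together until step 8.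

Step 1
Reactants: 1 (4R)-4-[(tert-butyldimethylsilyl)oxy]cyclopent-2-en-1-one
Product: 2 (1S,4R)-4-[(tert-butyldimethylsilyl)oxy]-1-methylcyclopent-2-en-1-ol (OH cis to OTBS)
Conditions: MeLi, Et2O, −78 °C; then H2O
Reagents that add atoms: methyllithium, [Li]C
Why: 1,2-addition of an organolithium to an enone, in which MeLi should attack the carbonyl carbon C10 opposite the C8 silyloxy group, so that C14 is installed and the new tertiary hydroxyl (1S) stands cis to O8.

Step 2
Reactants: 2 (1S,4R)-4-[(tert-butyldimethylsilyl)oxy]-1-methylcyclopent-2-en-1-ol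
Product: 4 2-[(1S,5R)-5-[(tert-butyldimethylsilyl)oxy]-3-methylcyclopent-2-en-1-yl]-N,N-dimethylacetamide, via ketene N,O-acetal 3 (not isolated)
Conditions: MeC(OMe)2NMe2, xylene, 140 °C, MeOH distilled off
Reagents that add atoms: N,N-dimethylacetamide dimethyl acetal, COC(C)(OC)N(C)C
Why: Eschenmoser–Claisen rearrangement, in which the ketene N,O-acetal shifts suprafacially so that C11 reaches C7 on the face that carried the hydroxyl (cis to O8, which sets C7) while the alkene moves to C6=C10 with C14 on it.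

Step 3
Reactants: 4 2-[(1S,5R)-5-[(tert-butyldimethylsilyl)oxy]-3-methylcyclopent-2-en-1-yl]-N,N-dimethylacetamide
Product: 6 (1R,5S)-7-methyl-2-oxabicyclo[3.3.0]oct-6-en-3-one, via hydroxy amide 5 (not isolated)
Conditions: 2 M aq HCl, THF, 40 °C
Reagents that add atoms: none
Why: Acidic desilylation followed by lactonisation of a γ-hydroxy amide, in which only the cis isomer can close ring B onto the cyclopentene, so material from the minor face of attack in step 1 stays open and is removed.

Step 4
Reactants: 6 (1R,5S)-7-methyl-2-oxabicyclo[3.3.0]oct-6-en-3-one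
Product: 8 (2R,3R)-5-oxo-2-(2-oxopropyl)oxolane-3-carbaldehyde (cis), via secondary ozonide 7 (not isolated)
Conditions: O3, CH2Cl2, −78 °C; then Me2S, −78 °C → rt; used crude
Reagents that add atoms: ozone, [O-][O+]=O
Why: Ozonolysis with reductive work-up splits the trisubstituted alkene into two unlike carbonyl groups (C6 aldehyde, C10 methyl ketone), so the two arms are differentiated from the start, and the neutral conditions should leave the epimerisable C7 alone.

Step 5
Reactants: 9 pent-4-yn-1-ol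
Product: 10 tert-butyl(pent-4-yn-1-yloxy)diphenylsilane
Conditions: TBDPSCl, imidazole, CH2Cl2, rt
Reagents that add atoms: tert-butyl(chloro)diphenylsilane, CC(C)(C)[Si](Cl)(c1ccccc1)c1ccccc1
Why: Standard silylation of a primary alcohol, giving an ether at O1 that outlasts the acid later used to remove the triethylsilyl group.

Step 6
Reactants: 8 (2R,3R)-5-oxo-2-(2-oxopropyl)oxolane-3-carbaldehyde; 10 tert-butyl(pent-4-yn-1-yloxy)diphenylsilane
Product: 13 (4S,5R)-4-[6-[(tert-butyldiphenylsilyl)oxy]-1-hydroxyhex-2-yn-1-yl]-5-(2-oxopropyl)oxolan-2-one (both C6 epimers), via lithium acetylide 11 (not isolated), via titanium acetylide 12 (not isolated)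
Conditions: 10, n-BuLi, THF, −78 °C; ClTi(OiPr)3, −78 → −40 °C; 8, −78 → −30 °C; then H2O
Reagents that add atoms: none
Why: Chemoselective carbonyl addition of an alkynyltitanium triisopropoxide, a weakly basic reagent that takes aldehydes far faster than ketones or lactones and should spare the acidic C7–H lying β to the O8 leaving group, while the C6 configuration is unimportant because steps 8 and 9 reset it.

Step 7
Reactants: 13 (4S,5R)-4-[6-[(tert-butyldiphenylsilyl)oxy]-1-hydroxyhex-2-yn-1-yl]-5-(2-oxopropyl)oxolan-2-one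
Product: 14 (4S,5R)-4-[6-[(tert-butyldiphenylsilyl)oxy]-1-hydroxyhex-2-yn-1-yl]-5-(2-methylprop-2-en-1-yl)oxolan-2-one (both C6 epimers)
Conditions: Zn, CH2Br2, TiCl4, THF/CH2Cl2, 0 °C → rt
Reagents that add atoms: dibromomethane, BrCBr
Why: Lombardo methylenation, a non-basic zinc–titanium methylene transfer that converts ketones beside lactones and free hydroxyl groups where a phosphorus ylide would risk E1cB loss of the O8 carboxylate, and it is placed after step 6 so that the aldehyde never coexists with the nucleophilic methallyl group.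

Step 8
Reactants: 14 (4S,5R)-4-[6-[(tert-butyldiphenylsilyl)oxy]-1-hydroxyhex-2-yn-1-yl]-5-(2-methylprop-2-en-1-yl)oxolan-2-one
Product: 15 (4R,5R)-4-[6-[(tert-butyldiphenylsilyl)oxy]hex-2-ynoyl]-5-(2-methylprop-2-en-1-yl)oxolan-2-one
Conditions: Dess–Martin periodinane, CH2Cl2, 0 °C → rt
Reagents that add atoms: none
Why: Dess–Martin oxidation of a propargylic alcohol under base-free conditions merges both C6 epimers into one ynone without enolising C7.

Step 9
Reactants: 15 (4R,5R)-4-[6-[(tert-butyldiphenylsilyl)oxy]hex-2-ynoyl]-5-(2-methylprop-2-en-1-yl)oxolan-2-one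
Product: 16 (4S,5R)-4-[(1R)-6-[(tert-butyldiphenylsilyl)oxy]-1-hydroxyhex-2-yn-1-yl]-5-(2-methylprop-2-en-1-yl)oxolan-2-one
Conditions: Ru[(R,R)-TsNCHPhCHPhNH](p-cymene) (2 mol %), i-PrOH, rt
Reagents that add atoms: none
Why: Noyori asymmetric transfer hydrogenation of an ynone, in which the base-free 16-electron (R,R) complex tells the alkynyl flank from the alkyl flank and should give the (6R) propargylic alcohol under catalyst control while leaving alkyne, alkene and lactone untouched.

Step 10
Reactants: 16 (4S,5R)-4-[(1R)-6-[(tert-butyldiphenylsilyl)oxy]-1-hydroxyhex-2-yn-1-yl]-5-(2-methylprop-2-en-1-yl)oxolan-2-one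
Product: 17 (3aS,4R,7aR)-5-[5-[(tert-butyldiphenylsilyl)oxy]pent-1-en-2-yl]-4-hydroxy-6-methyl-3a,4,7,7a-tetrahydro-1-benzofuran-2(3H)-one
Conditions: second-generation Grubbs catalyst RuCl2(=CHPh)(PCy3)(H2IMes) (10 mol % in two portions), toluene (0.005 M), 80 °C, Ar
Reagents that add atoms: none
Why: This is a ring-closing enyne metathesis that starts at the alkyne: after one initiating turnover of the benzylidene, the propagating Ru=CH2 adds across C5≡C4 with its carbon on the less hindered C4 (next to the unbranched C3H2) and the metal on C5 (next to the branched carbinol C6), and opening of the ruthenacyclobutene gives the vinylcarbene Ru=C5–C4(=C15H2). That carbene engages the methallyl alkene through a ruthenacyclobutane, and cycloreversion forms C5=C10 and returns Ru=CH2, so 17 is an isomer of 16 in which a methallyl CH2 has become C15. The closest known reaction type is the closure of 1,7-enynes bearing a 1,1-disubstituted alkene and an internal alkyne to 1-alkenylcyclohexenes with N-heterocyclic-carbene ruthenium catalysts. Ring A closes in the exo mode as a six-membered ring with C4=C15 left outside it, whereas the endo alternative would be a seven-membered ring joined through C4=C10. No stereocentre is created, and C6, C7 and C8 are spectators. The step needs exo over endo closure and cyclisation over chain coupling; the first should follow from the alkyne regiochemistry and the ring size, the second from high dilution and from the cis placement of both arms on ring B, which keeps C5 and C10 close.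

Step 11
Reactants: 17 (3aS,4R,7aR)-5-[5-[(tert-butyldiphenylsilyl)oxy]pent-1-en-2-yl]-4-hydroxy-6-methyl-3a,4,7,7a-tetrahydro-1-benzofuran-2(3H)-one
Product: 18 (3aS,4R,7aR)-5-[(2S)-5-[(tert-butyldiphenylsilyl)oxy]pentan-2-yl]-4-hydroxy-6-methyl-3a,4,7,7a-tetrahydro-1-benzofuran-2(3H)-one
Conditions: [Ir(cod)(PCy3)(py)]PF6 (5 mol %), H2 (1 atm), CH2Cl2, 0 °C, stopped after one equivalent of H2
Reagents that add atoms: none
Why: Hydroxyl-directed homogeneous hydrogenation, in which iridium bound to O6 reaches the twisted diene only at the 1,1-disubstituted C4=C15 alkene in the rotamer that turns C15 toward the O6 face and delivers hydrogen to the face of C4 looking at C6, which should set 4S and leave the tetrasubstituted C5=C10 alkene intact.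

Step 12
Reactants: 18 (3aS,4R,7aR)-5-[(2S)-5-[(tert-butyldiphenylsilyl)oxy]pentan-2-yl]-4-hydroxy-6-methyl-3a,4,7,7a-tetrahydro-1-benzofuran-2(3H)-one
Product: 19 (3aR,4R,7aR)-5-[(2S)-5-[(tert-butyldiphenylsilyl)oxy]pentan-2-yl]-6-methyl-4-[(triethylsilyl)oxy]-3a,4,7,7a-tetrahydro-1-benzofuran-2(3H)-one
Conditions: TESOTf, 2,6-lutidine, CH2Cl2, −78 → 0 °C
Reagents that add atoms: triethylsilyl trifluoromethanesulfonate, CC[Si](CC)(CC)OS(=O)(=O)C(F)(F)F
Why: Silylation with a silyl triflate and a hindered pyridine base covers the crowded O6 hydroxyl, which as an alkoxide in step 13 could attack C12 and shift the lactone from O8 to O6.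

Step 13
Reactants: 19 (3aR,4R,7aR)-5-[(2S)-5-[(tert-butyldiphenylsilyl)oxy]pentan-2-yl]-6-methyl-4-[(triethylsilyl)oxy]-3a,4,7,7a-tetrahydro-1-benzofuran-2(3H)-one
Product: 23 (3aR,4R,7aR)-5-[(2S)-5-[(tert-butyldiphenylsilyl)oxy]pentan-2-yl]-6-methyl-3-methylidene-4-[(triethylsilyl)oxy]-3a,4,7,7a-tetrahydro-1-benzofuran-2(3H)-one, via lithium enolate 20 (not isolated), via Mannich base 21 (not isolated), via methiodide 22 (not isolated)
Conditions: LiN(iPr)2, THF, −78 °C; Me2N=CH2 I, −78 °C → rt; MeI, CH2Cl2, rt; aq NaHCO3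
Reagents that add atoms: Eschenmoser's salt (N,N-dimethylmethyleneiminium iodide), C=[N+](C)C.[I-]
Why: α-Methylenation of a lactone by Mannich reaction of its lithium enolate with Eschenmoser's salt, quaternisation and Hofmann-type elimination, with C11 as the only acidic position and ending sp2, so no stereocentre is at stake.

Step 14
Reactants: 23 (3aR,4R,7aR)-5-[(2S)-5-[(tert-butyldiphenylsilyl)oxy]pentan-2-yl]-6-methyl-3-methylidene-4-[(triethylsilyl)oxy]-3a,4,7,7a-tetrahydro-1-benzofuran-2(3H)-one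
Product: 24 (3aS,4R,7aR)-5-[(2S)-5-[(tert-butyldiphenylsilyl)oxy]pentan-2-yl]-4-hydroxy-6-methyl-3-methylidene-3a,4,7,7a-tetrahydro-1-benzofuran-2(3H)-one
Conditions: AcOH, THF, H2O, rt
Reagents that add atoms: none
Why: Selective acid solvolysis of a triethylsilyl ether, which is far more labile than the tert-butyldiphenylsilyl ether at O1.

Step 15
Reactants: 24 (3aS,4R,7aR)-5-[(2S)-5-[(tert-butyldiphenylsilyl)oxy]pentan-2-yl]-4-hydroxy-6-methyl-3-methylidene-3a,4,7,7a-tetrahydro-1-benzofuran-2(3H)-one; 25 (2R)-2-methylbutanoic acid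
Product: 27 (3aR,4R,7aR)-5-[(2S)-5-[(tert-butyldiphenylsilyl)oxy]pentan-2-yl]-6-methyl-3-methylidene-2-oxo-2,3,3a,4,7,7a-hexahydro-1-benzofuran-4-yl (2R)-2-methylbutanoate, via O-acylisourea 26 (not isolated)
Conditions: DCC, DMAP, CH2Cl2, 0 °C → rt
Reagents that add atoms: none
Why: Steglich esterification, in which a simple α-alkyl acid should keep its (R) centre under carbodiimide activation and the C6–O bond is not broken, so 6R is retained.

Step 16
Reactants: 27 (3aR,4R,7aR)-5-[(2S)-5-[(tert-butyldiphenylsilyl)oxy]pentan-2-yl]-6-methyl-3-methylidene-2-oxo-2,3,3a,4,7,7a-hexahydro-1-benzofuran-4-yl (2R)-2-methylbutanoate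
Product: 28 (3aR,4R,7aR)-5-[(2S)-5-hydroxypentan-2-yl]-6-methyl-3-methylidene-2-oxo-2,3,3a,4,7,7a-hexahydro-1-benzofuran-4-yl (2R)-2-methylbutanoate
Conditions: HF·pyridine, THF, 0 °C → rt
Reagents that add atoms: none
Why: Fluoride-mediated desilylation under mildly acidic conditions that should spare the Michael-acceptor lactone and the ester.

**Compound list**
1 | (4R)-4-[(tert-butyldimethylsilyl)oxy]cyclopent-2-en-1-one | O=C1C=C[C@H](O[Si](C)(C)C(C)(C)C)C1 | starting material
2 | (1S,4R)-4-[(tert-butyldimethylsilyl)oxy]-1-methylcyclopent-2-en-1-ol | C[C@@]1(O)C=C[C@H](O[Si](C)(C)C(C)(C)C)C1 | intermediate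
3 | 1-(dimethylamino)ethenyl ether of 2 (ketene N,O-acetal) | C[C@@]1(OC(=C)N(C)C)C=C[C@H](O[Si](C)(C)C(C)(C)C)C1 | intermediate
4 | 2-[(1S,5R)-5-[(tert-butyldimethylsilyl)oxy]-3-methylcyclopent-2-en-1-yl]-N,N-dimethylacetamide | CN(C)C(=O)C[C@H]1C=C(C)C[C@H]1O[Si](C)(C)C(C)(C)C | intermediate
5 | 2-[(1S,5R)-5-hydroxy-3-methylcyclopent-2-en-1-yl]-N,N-dimethylacetamide | CN(C)C(=O)C[C@H]1C=C(C)C[C@H]1O | intermediate
6 | (1R,5S)-7-methyl-2-oxabicyclo[3.3.0]oct-6-en-3-one | C1C(=O)O[C@@H]2CC(C)=C[C@H]12 | intermediate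
7 | secondary ozonide of 6 (1,2,4-trioxolane bridging C6 and C10, ozonide carbons undefined) | C1C(=O)O[C@@H]2CC3(C)OOC(O3)[C@H]12 | intermediate
8 | (2R,3R)-5-oxo-2-(2-oxopropyl)oxolane-3-carbaldehyde | C1C(=O)O[C@H](CC(C)=O)[C@@H]1C=O | intermediate
9 | pent-4-yn-1-ol | C#CCCCO | starting material
10 | tert-butyl(pent-4-yn-1-yloxy)diphenylsilane | C#CCCCO[Si](c1ccccc1)(c1ccccc1)C(C)(C)C | intermediate
11 | lithium acetylide of 10 | [Li]C#CCCCO[Si](c1ccccc1)(c1ccccc1)C(C)(C)C | intermediate
12 | triisopropoxytitanium acetylide of 10 | CC(C)O[Ti](OC(C)C)(OC(C)C)C#CCCCO[Si](c1ccccc1)(c1ccccc1)C(C)(C)C | intermediate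
13 | (4S,5R)-4-[6-[(tert-butyldiphenylsilyl)oxy]-1-hydroxyhex-2-yn-1-yl]-5-(2-oxopropyl)oxolan-2-one, both C6 epimers | C1C(=O)O[C@H](CC(C)=O)[C@@H]1C(O)C#CCCCO[Si](c1ccccc1)(c1ccccc1)C(C)(C)C | intermediate
14 | (4S,5R)-4-[6-[(tert-butyldiphenylsilyl)oxy]-1-hydroxyhex-2-yn-1-yl]-5-(2-methylprop-2-en-1-yl)oxolan-2-one, both C6 epimers | C1C(=O)O[C@H](CC(C)=C)[C@@H]1C(O)C#CCCCO[Si](c1ccccc1)(c1ccccc1)C(C)(C)C | intermediate
15 | (4R,5R)-4-[6-[(tert-butyldiphenylsilyl)oxy]hex-2-ynoyl]-5-(2-methylprop-2-en-1-yl)oxolan-2-one | C1C(=O)O[C@H](CC(C)=C)[C@@H]1C(=O)C#CCCCO[Si](c1ccccc1)(c1ccccc1)C(C)(C)C | intermediate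
16 | (4S,5R)-4-[(1R)-6-[(tert-butyldiphenylsilyl)oxy]-1-hydroxyhex-2-yn-1-yl]-5-(2-methylprop-2-en-1-yl)oxolan-2-one | C1C(=O)O[C@H](CC(C)=C)[C@@H]1[C@@H](O)C#CCCCO[Si](c1ccccc1)(c1ccccc1)C(C)(C)C | intermediate
17 | (3aS,4R,7aR)-5-[5-[(tert-butyldiphenylsilyl)oxy]pent-1-en-2-yl]-4-hydroxy-6-methyl-3a,4,7,7a-tetrahydro-1-benzofuran-2(3H)-one | C1C(=O)O[C@@H]2CC(C)=C(C(=C)CCCO[Si](c3ccccc3)(c3ccccc3)C(C)(C)C)[C@H](O)[C@H]12 | intermediate
18 | (3aS,4R,7aR)-5-[(2S)-5-[(tert-butyldiphenylsilyl)oxy]pentan-2-yl]-4-hydroxy-6-methyl-3a,4,7,7a-tetrahydro-1-benzofuran-2(3H)-one | C1C(=O)O[C@@H]2CC(C)=C([C@@H](C)CCCO[Si](c3ccccc3)(c3ccccc3)C(C)(C)C)[C@H](O)[C@H]12 | intermediate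
19 | O6-triethylsilyl ether of 18 | C1C(=O)O[C@@H]2CC(C)=C([C@@H](C)CCCO[Si](c3ccccc3)(c3ccccc3)C(C)(C)C)[C@H](O[Si](CC)(CC)CC)[C@H]12 | intermediate
20 | lithium enolate of 19 | C1=C(O[Li])O[C@@H]2CC(C)=C([C@@H](C)CCCO[Si](c3ccccc3)(c3ccccc3)C(C)(C)C)[C@H](O[Si](CC)(CC)CC)[C@H]12 | intermediate
21 | C11-(dimethylaminomethyl) derivative of 19 (C11 undefined) | CN(C)CC1C(=O)O[C@@H]2CC(C)=C([C@@H](C)CCCO[Si](c3ccccc3)(c3ccccc3)C(C)(C)C)[C@H](O[Si](CC)(CC)CC)[C@H]12 | intermediate
22 | trimethylammonium iodide derived from 21 | C[N+](C)(C)CC1C(=O)O[C@@H]2CC(C)=C([C@@H](C)CCCO[Si](c3ccccc3)(c3ccccc3)C(C)(C)C)[C@H](O[Si](CC)(CC)CC)[C@H]12.[I-] | intermediate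
23 | (3aR,4R,7aR)-5-[(2S)-5-[(tert-butyldiphenylsilyl)oxy]pentan-2-yl]-6-methyl-3-methylidene-4-[(triethylsilyl)oxy]-3a,4,7,7a-tetrahydro-1-benzofuran-2(3H)-one | C=C1C(=O)O[C@@H]2CC(C)=C([C@@H](C)CCCO[Si](c3ccccc3)(c3ccccc3)C(C)(C)C)[C@H](O[Si](CC)(CC)CC)[C@H]12 | intermediate
24 | (3aS,4R,7aR)-5-[(2S)-5-[(tert-butyldiphenylsilyl)oxy]pentan-2-yl]-4-hydroxy-6-methyl-3-methylidene-3a,4,7,7a-tetrahydro-1-benzofuran-2(3H)-one | C=C1C(=O)O[C@@H]2CC(C)=C([C@@H](C)CCCO[Si](c3ccccc3)(c3ccccc3)C(C)(C)C)[C@H](O)[C@H]12 | intermediate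
25 | (2R)-2-methylbutanoic acid | CC[C@@H](C)C(=O)O | starting material
26 | O-acylisourea from 25 and DCC | CC[C@@H](C)C(=O)OC(=NC1CCCCC1)NC1CCCCC1 | intermediate
27 | O1-tert-butyldiphenylsilyl ether of the target | C=C1C(=O)O[C@@H]2CC(C)=C([C@@H](C)CCCO[Si](c3ccccc3)(c3ccccc3)C(C)(C)C)[C@H](OC(=O)[C@H](C)CC)[C@H]12 | intermediate
28 | (3aR,4R,7aR)-5-[(2S)-5-hydroxypentan-2-yl]-6-methyl-3-methylidene-2-oxo-2,3,3a,4,7,7a-hexahydro-1-benzofuran-4-yl (2R)-2-methylbutanoate | C=C1C(=O)O[C@@H]2CC(C)=C([C@@H](C)CCCO)[C@H](OC(=O)[C@H](C)CC)[C@H]12 | target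

**Totals**
Total step count: 16.
Longest linear sequence: 15 steps (steps 1–4 and 6–16, counted from 1).

**Steps most likely to fail**

Step 10. The closure must build a tetrasubstituted alkene from a fully substituted vinylcarbene and a 1,1-disubstituted alkene.
- What may go wrong: slow ring closure could let the methylidene decay, let the alkyne insert in the reverse sense (endo closure to a seven-membered ring), or let chains couple with one another.
- Fallback: the event is split into two known metatheses. Setting out from 16, cross enyne metathesis with ethene (second-generation Grubbs catalyst, ethene 1 atm, CH2Cl2, 40 °C) should give the 2,3-dimethylidene triene F1. Ring-closing diene metathesis of its C5=CH2 and C10=CH2 groups with the less crowded RuCl2(=CH-2-iPrOC6H4)[1,3-bis(2-methylphenyl)imidazolidin-2-ylidene] (toluene, 80 °C) comes back to the route at 17.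

Step 11. Stereocontrol rests on one rotamer about C4–C5 and on O6 holding the metal.
- What may go wrong: free rotation or a pseudoequatorial hydroxyl would erode facial selectivity at C4, and a long contact time could lead to reduction of C5=C10 or to 1,4-addition of hydrogen across the diene.
- Fallback: control is moved from the substrate to the catalyst. Setting out from 17, silylation (TESOTf, 2,6-lutidine) gives the diene triethylsilyl ether F2. Its 1,1-disubstituted alkene is then hydrogenated with a chiral iridium N,P complex, [Ir(cod)(tBu-PHOX)][B(3,5-(CF3)2C6H3)4], with both ligand antipodes tried and the matched one kept. This comes back to the route at 19, one step further on.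

Step 6. The keto aldehyde carries an acidic C7–H next to a β-acyloxy leaving group.
- What may go wrong: epimerisation at C7, β-elimination that opens ring B, or competing attack at the ketone could erode the addition.
- Fallback: the carbanion route is replaced by a Nozaki–Hiyama–Kishi-type coupling. Setting out from 10, iodination (N-iodosuccinimide, cat. AgNO3, acetone) gives the 1-iodoalkyne F3. Treatment of F3 with CrCl2 in THF at rt forms a non-basic, aldehyde-selective alkynylchromium species in the presence of 8, and this comes back to the route at 13.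

**Further compounds**
F1 | step 10 | (4S,5R)-4-[(1R)-6-[(tert-butyldiphenylsilyl)oxy]-1-hydroxy-2,3-dimethylidenehexyl]-5-(2-methylprop-2-en-1-yl)oxolan-2-one | C1C(=O)O[C@H](CC(C)=C)[C@@H]1[C@@H](O)C(=C)C(=C)CCCO[Si](c1ccccc1)(c1ccccc1)C(C)(C)C
F2 | step 11 | O6-triethylsilyl ether of 17 | C1C(=O)O[C@@H]2CC(C)=C(C(=C)CCCO[Si](c3ccccc3)(c3ccccc3)C(C)(C)C)[C@H](O[Si](CC)(CC)CC)[C@H]12
F3 | step 6 | tert-butyl[(5-iodopent-4-yn-1-yl)oxy]diphenylsilane | IC#CCCCO[Si](c1ccccc1)(c1ccccc1)C(C)(C)C
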